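Compound numbers used throughout are those of the steps and the compound list below. Germacrane-type numbering: C1 and C5 are the cyclobutane CH carbons, C2 carries an acetate, C4 the methyl carbinol, C6 the lactone oxygen, C8 the tiglate, C10 a methyl group, C13 is the acetoxymethyl carbon. Ring A = C1–C5, ring B = C1, C5, C6, C10, ring C = C6–C10.

## The problem

Compound 32 is a linear 5-4-5 carbocycle in which cyclopentane rings A and C are fused to opposite bonds of cyclobutane ring B, with a butenolide (C6–O–C12(=O)–C11=C7) fused onto ring C. In this stereoisomer both five-membered rings lie on the same face of ring B (cis-syn-cis), so the skeleton is a strained cup, and the ring-fusion carbons C6 (oxygenated) and C10 (methylated) are adjacent quaternary centres. Of the seven stereocentres (C1, C2, C4, C5, C6, C8, C10), C6 and C10 must be fixed absolutely; they can then direct C1 and C5. Once the cup exists only the convex faces are open, and that is where the oxygens at C2, C4 and C8 sit. The tiglate will not survive hydrogenation, hydrogen-atom transfer or strong nucleophiles, the γ-acyloxy butenolide can epimerise at C8 in base, and the tertiary C4 alcohol can eliminate. The C6 oxygen is a cyclobutanol oxygen, which invites retro-aldol cleavage whenever a carbonyl sits at C4 and α-ketol ring expansion whenever C7 is a ketone. The handle for the key step lies in ring A: C2 is an oxygen-bearing CH attached to C1, and the C4 carbinol is the Markovnikov hydrate of a C3=C4 olefin. Ring A is therefore a cyclopentene whose C3 can arrive as a carbene, generated from an acetyl group on C5, and insert into a C–H bond of a CH2O arm on C1.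

## Retrosynthesis

**Ester periphery (32 ⇒ 31 ⇒ 30).** The two acetate C–O bonds at C2 and C13 are cut first, then the silyl ether at C13. Both hydroxyls of 31 are non-tertiary, so one acetylation serves both, provided the tertiary C4 alcohol is left alone. The tiglate is kept in place at this point, because a free C8 hydroxyl could not be told apart from the C2 hydroxyl later.

**Butenolide (30 ⇒ 28 ⇒ 26 + 9).** The C7=C11 double bond is cut as an intramolecular Horner–Wadsworth–Emmons reaction and the C6–O acyl bond as an esterification. The alternative, adding C13 to a preformed unsubstituted butenolide, would require α-functionalisation of a β,β-disubstituted butenolide, for which no direct method is available; here C13 arrives with the phosphonate acid 9 (from 5 and 6 through 7 and 8). The precursor is the tricyclic α-ketol 26. The forward reaction must acylate only the C6 hydroxyl, which is why the cis-1,3 diol at C2/C4 is masked for that moment (27, 28, 29), and the base must be mild enough to spare C8.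

**Ring C oxidation pattern (26 ⇒ 25 ⇒ 23 + 24; 23 ⇒ 21 ⇒ 20 ⇒ 19).** The cuts are the tiglate ester bond, the C8–O bond, the C7 ketal and the C4–O bond. C8 is oxygenated at the ketone stage because C6 is quaternary and the C7 ketone can enolise only toward C8; doing it after the lactone exists would need a γ-functionalisation of the butenolide. The C4 hydroxyl is introduced by hydration of the C3=C4 olefin before any unsaturated ester is present, since hydrogen-atom transfer would not distinguish the tiglate. Both oxygens must be delivered to exo faces, which the cup enforces.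

**Ring A, the key cut (19 ⇒ 16 + 17).** The C2–C3 single bond and the C3=C4 double bond are cut: C3 is removed altogether and comes from 17. An aldol closure through the acetyl methyl group would instead put a ketone at C4, and the methyl group would then have to be added from the exo face, giving the wrong C4 epimer. Closing C1–C2 or C4–C5 would mean forming bonds on the cyclobutane itself. The carbene route uses the C2 oxygen twice, as the activating group for insertion and as the eventual acetate oxygen. The precursor 16 is only a bicyclo[3.2.0]heptane with two cis arms. The forward step requires that the C2 hydrogens be the only C–H bonds in a 1,5 relationship to the carbene, so C7 must be a ketal with no hydrogen. The C6 silyl ether is carried over from the cycloaddition and not exchanged, because a free C6 hydroxyl β to the acetyl group would cleave by retro-aldol reaction.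

**Cyclobutane (16 ⇒ 15 ⇒ 14 + 4).** The two C–H bonds at C1 and C5 are cut (hydrogenation), then C1–C10 and C5–C6 as a polar [2+2] cycloaddition of silyl enol ether 14 with ynone 4. A photochemical enone–alkyne cycloaddition would not control the orientation of an unsymmetrical alkyne, whereas the donor–acceptor pairing fixes it here. The fragments are simple and the ring fusion can only be cis. The forward reactions must give one absolute configuration at C6/C10 (separation of diastereomers on the chiral ketal) and must place hydrogen on the face of ring B opposite ring C.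

**Fragments (14 ⇒ 12 ⇒ 10 + 11; 4 ⇒ 1 + 2).** The ketal of 12 protects C7, removes the C7 hydrogen that would compete in the key step, and carries the resolving stereocentres from diol 11. The only enolisable position of 12 is the methyl-bearing carbon, so 14 is a single regioisomer. Ynone 4 is one acylation from 1 and 2.

## Roads not taken

**Alternative 1:** The cut removes both cross-ring bonds of ring B (C1–C5 and C6–C10), opening the tiglate-free compound into the ten-membered triene lactone A1. Forward, irradiation of A1 would join the two ring olefins across the ring and give A2, one acylation from 32.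
- Merits: two C–C bonds, three rings and four stereocentres in one step, with no protecting groups on the core. In bond economy and step count after A1 this road is clearly better than the chosen one.
- Weak points: A1 needs both ring olefins cis inside a functionalised ten-membered ring that already holds the C2, C4 and C8 stereocentres and an enol lactone conjugated to the butenolide. Under irradiation that conjugated dienyl lactone is expected to isomerise about its double bonds. The cis-syn-cis product also requires the parallel, face-to-face conformer, and nothing in A1 enforces it over crossed or anti adducts.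
- Comparison: the chosen plan offers ring closures on small rigid bicycles whose faces are distinguishable, and no macrocycle of defined olefin geometry to make. It pays for this with fourteen linear steps.

**Alternative 2:** The cut is C8–C9 and the C10–methyl bond, with rings A and B made first as α-methylene cyclobutanone A3. Forward, a sulfur-stabilised acyl-anion equivalent adds to the exocyclic methylene and the C10 enolate is methylated from the convex face to give A4; ring C is then closed by aldol addition onto the C6 carbonyl.
- Merits: convergent, with C2 and C4 set early on a simple bicycle. Convex-face methylation puts the C9 chain on the concave face, as the cup requires. It avoids both the cycloaddition of two tetrasubstituted partners and the hydrogenation-face question, and in those two respects is as good as or better than the chosen plan.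
- Weak points: A3 is a strained, polymerisation-prone acceptor. Conjugate rather than carbonyl addition, and C- rather than O-alkylation of a cyclobutanone enolate at a centre becoming quaternary, are both uncertain. After A4, ring C arrives with its carbonyl at C8 and a bare CH2 at C7, so the C6 hydroxyl is a cyclobutanol β to a ketone (retro-aldol) and C7 still has to be oxidised before a butenolide can be made.
- Comparison: the chosen plan brings the C6 oxygen and C7 carbonyl in from 10 at the right oxidation level, at the price of a cycloaddition that needs a fallback.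

Key step: step 9

Assumption: the sense of induction by the dimethyldioxolane in step 7 cannot be predicted; the route is written with diol 11 and takes on whichever separated diastereomer has the ring-fusion configuration drawn for 15 (the enantiomeric diol serves equally if that one proves minor).

Convention for names: β is the face of ring B carrying H1, H5, the C10 methyl and the C6 oxygen; rings A and C both lie on the α face. On a five-membered ring, exo means pointing away from the pocket between rings A and C, endo into it. TBS = tert-butyldimethylsilyl.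

## Route

Step 1
Reactants: 1 tert-butyldimethyl(prop-2-yn-1-yloxy)silane; 2 N-methoxy-N-methylacetamide
Product: 4 5-[(tert-butyldimethylsilyl)oxy]pent-3-yn-2-one, via lithium acetylide 3 (not isolated)
Conditions: n-BuLi, THF, −78 °C; then 2, −78 to −20 °C; cold aq. NH4Cl
Reagents that add atoms: none
Why: Acylation of a lithium acetylide with a Weinreb amide; the chelated tetrahedral adduct prevents over-addition, and the cold quench keeps the released amine from adding to the ynone.

Step 2
Reactants: 5 benzyl 2-(diethoxyphosphoryl)acetate; 6 formaldehyde (used as paraformaldehyde)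
Product: 7 benzyl 2-(diethoxyphosphoryl)-3-hydroxypropanoate (racemic)
Conditions: (CH2O)n (1.1 equiv), piperidine (cat.), THF, 60 °C
Reagents that add atoms: none
Why: Amine-catalysed aldol-type hydroxymethylation of the doubly activated methylene; with one equivalent of formaldehyde and no stoichiometric base the reaction should stop at the mono-adduct.

Step 3
Reactants: 7 benzyl 2-(diethoxyphosphoryl)-3-hydroxypropanoate
Product: 8 benzyl 3-[(tert-butyldimethylsilyl)oxy]-2-(diethoxyphosphoryl)propanoate (racemic)
Conditions: TBSCl, imidazole, CH2Cl2, 0 °C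
Reagents that add atoms: tert-butyldimethylsilyl chloride, CC(C)(C)[Si](C)(C)Cl
Why: Standard silylation of a primary alcohol under conditions too weakly basic to trigger β-elimination.

Step 4
Reactants: 8 benzyl 3-[(tert-butyldimethylsilyl)oxy]-2-(diethoxyphosphoryl)propanoate
Product: 9 3-[(tert-butyldimethylsilyl)oxy]-2-(diethoxyphosphoryl)propanoic acid (racemic)
Conditions: H2 (1 atm), 10% Pd/C, EtOAc, 23 °C
Reagents that add atoms: none
Why: Neutral hydrogenolysis of the benzyl ester frees the acid without the basic conditions that could eliminate the β-silyloxy group.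

Step 5
Reactants: 10 3-methylcyclopentane-1,2-dione; 11 (2R,3R)-butane-2,3-diol
Product: 12 (2R,3R)-2,3,7-trimethyl-1,4-dioxaspiro[4.4]nonan-6-one (both epimers at the methyl-bearing C7)
Conditions: TsOH·H2O (cat.), benzene, reflux, Dean–Stark trap
Reagents that add atoms: none
Why: Acid-catalysed ketalisation with azeotropic water removal; the dione reacts through its enol, whose double bond lies toward the methyl group, so the carbonyl remote from the methyl group is ketalised, and that ketal is also the less hindered one. The methyl-bearing carbon is left unset because it becomes sp2 in step 6.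

Step 6
Reactants: 12 (2R,3R)-2,3,7-trimethyl-1,4-dioxaspiro[4.4]nonan-6-one
Product: 14 tert-butyldimethyl{[(2R,3R)-2,3,7-trimethyl-1,4-dioxaspiro[4.4]non-6-en-6-yl]oxy}silane, via potassium enolate 13 (not isolated)
Conditions: KN(SiMe3)2, THF, −78 °C; then TBSCl, −78 to 23 °C
Reagents that add atoms: tert-butyldimethylsilyl chloride, CC(C)(C)[Si](C)(C)Cl
Why: The ketone has a single α-hydrogen (the other α-carbon is the ketal), so deprotonation and O-silylation give one tetrasubstituted silyl enol ether.

Step 7
Reactants: 14 tert-butyldimethyl{[(2R,3R)-2,3,7-trimethyl-1,4-dioxaspiro[4.4]non-6-en-6-yl]oxy}silane; 4 5-[(tert-butyldimethylsilyl)oxy]pent-3-yn-2-one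
Product: 15 ring B/C cyclobutene (bicyclo[3.2.0]hept-6-ene): C1=C5 olefin with CH2OTBS on C1 and acetyl on C5, OTBS on C6 and methyl on C10 cis on the β face, C7 as (4R,5R)-4,5-dimethyl-1,3-dioxolane
Conditions: Tf2NH (3 mol%), CH2Cl2, −78 °C; chromatographic separation of the two ketal diastereomers
Reagents that add atoms: none
Why: Acid-catalysed stepwise [2+2] cycloaddition of a silyl enol ether with an acetylenic carbonyl acceptor: Mukaiyama–Michael attack of C10 on the ynone β-carbon, then closure of the allenolate α-carbon on the C6 silyloxocarbenium ion, so polarity fixes the regiochemistry and the fusion can only be cis. The C2-symmetric ketal turns the two ring-fusion enantiomers into separable diastereomers, which is how the absolute configuration at C6 and C10 is secured.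

Step 8
Reactants: 15 ring B/C cyclobutene
Product: 16 cis acetyl/silyloxymethyl cyclobutane: 15 with H1 and H5 on the β face, so that CH2OTBS on C1 and acetyl on C5 are both α, cis to ring C
Conditions: H2 (1 atm), 10% Pd/C, EtOAc, 23 °C
Reagents that add atoms: none
Why: Heterogeneous syn-hydrogenation of a strained tetrasubstituted cyclobutene; adsorption is expected on the β face, which carries only the angular methyl group and a silyloxy oxygen, and not on the α face screened by ring C and its spiro ketal. Neutral conditions keep the epimerisable C5 centre cis.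

Step 9
Reactants: 16 cis acetyl/silyloxymethyl cyclobutane; 17 trimethylsilyldiazomethane
Product: 19 tricyclic ring A cyclopentene: cis-syn-cis 5-4-5 tricycle with C3=C4 olefin (methyl on C4), exo OTBS at C2, β OTBS at C6, β methyl at C10, C7 dioxolane, via alkylidene carbene 18 (not isolated)
Conditions: Me3SiCHN2, n-BuLi, THF, −78 °C; then 16, −78 to 0 °C; aq. NH4Cl
Reagents that add atoms: none
Why: Lithiated 17 adds to the methyl ketone, the adduct loses lithium trimethylsilanolate in a Peterson-type elimination, and the resulting diazoalkene sheds N2 to give carbene 18 at C3. The closest known reaction type is the conversion of ketones into cyclopentenes by alkylidene-carbene 1,5 C–H insertion with this reagent (Seyferth–Gilbert/Colvin-type carbene generation). The singlet carbene inserts in a concerted three-centre transition state into a C2–H bond five atoms away, forming C2–C3 and leaving C3=C4; this 1,5 insertion closes ring A, which must be cis-fused to ring B because both arms already sit on the α face. The new stereocentre C2 is formed with retention, and which hydrogen reacts is decided by the silyloxy group taking the exo position in the transition state, away from the pocket under ring C. The step needs site selectivity, and the substrate secures it: the two C2 hydrogens are the only C–H bonds in a 1,5 relationship (C6 and C10 are quaternary, C7 is a ketal) and they are activated by the adjacent oxygen. The C6 silyloxy group is trans to the carbene arm on the cyclobutane, so O–Si insertion is geometrically closed, and 1,2-shift to an alkyne is slow for a dialkyl carbene. Pre-forming the reagent at −78 °C lets addition outrun enolisation at the epimerisable C5.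

Step 10
Reactants: 19 tricyclic ring A cyclopentene
Product: 20 C4 carbinol: 19 hydrated across C3=C4, with the C4 hydroxyl exo (cis to the C2 OTBS) and the C4 methyl endo
Conditions: Co(acac)2 (20 mol%), PhSiH3, O2 (1 atm), THF, 23 °C; then aq. Na2S2O3
Reagents that add atoms: dioxygen, O=O
Why: Mukaiyama hydration: hydrogen-atom transfer to C3 gives the tertiary C4 radical (Markovnikov), which O2 traps on the exo face because the endo face points into the pocket; the peroxide is reduced in situ. No unsaturated ester is present yet, so there is no competing acceptor.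

Step 11
Reactants: 20 C4 carbinol
Product: 21 C7 ketone: 20 with the dioxolane replaced by C7=O
Conditions: PPTS, acetone/H2O (10:1), 55 °C
Reagents that add atoms: water, O
Why: Acid-catalysed ketal hydrolysis driven by exchange with acetone; PPTS is mild enough for the secondary and the hindered tertiary silyl ether and for the tertiary alcohol.

Step 12
Reactants: 21 C7 ketone
Product: 23 C8 alcohol: 21 with an exo hydroxyl at C8 (cis to the C10 methyl and the C6 OTBS), via dipotassium enolate–alkoxide 22 (not isolated)
Conditions: KN(SiMe3)2 (2.2 equiv), THF, −78 °C; then 2-(phenylsulfonyl)-3-phenyloxaziridine, −78 °C; aq. NH4Cl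
Reagents that add atoms: 2-(phenylsulfonyl)-3-phenyloxaziridine, O=S(=O)(N1OC1c2ccccc2)c3ccccc3
Why: Davis oxidation of the potassium enolate; C8 is the only enolisable position because C6 is quaternary, and the oxaziridine can reach only the exo face of ring C, the endo face being closed by rings B and A. The C4 alkoxide is a spectator.

Step 13
Reactants: 23 C8 alcohol; 24 (E)-2-methylbut-2-enoyl chloride (tigloyl chloride)
Product: 25 C8 tiglate of 23
Conditions: 24, pyridine, DMAP (cat.), CH2Cl2, 0 to 23 °C
Reagents that add atoms: none
Why: Acylation of the only secondary alcohol; the tertiary C4 alcohol is inert under these conditions, and pyridine rather than a stronger amine avoids vinylketene formation and loss of the E geometry.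

Step 14
Reactants: 25 C8 tiglate
Product: 26 triol: 25 without both silyl groups (hydroxyls at C2, C4 and C6; C7 ketone; C8 tiglate)
Conditions: 48% aq. HF, MeCN, 23 °C
Reagents that add atoms: none
Why: Acidic fluoride cleavage removes the secondary and the hindered tertiary silyl ether without generating the C6 alkoxide, which would invite α-ketol shift, and without touching the esters.

Step 15
Reactants: 26 triol; 9 3-[(tert-butyldimethylsilyl)oxy]-2-(diethoxyphosphoryl)propanoic acid
Product: 28 C6 phosphonate ester with C2,C4-O-phenylboronate (epimers at the phosphonate carbon), via C2,C4-O-phenylboronate 27 (not isolated)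
Conditions: PhB(OH)2, 4 Å MS, CH2Cl2, 23 °C; then 9, DCC, DMAP (cat.), 0 to 23 °C
Reagents that add atoms: phenylboronic acid, OB(O)c1ccccc1
Why: The cis-1,3 diol at C2/C4 is tied up as a six-membered cyclic boronate, leaving the C6 hydroxyl as the only free one; Steglich esterification then acylates it. Phosphonoacetic acids can react through the ketene derived from the O-acylisourea, which suits a hindered tertiary alcohol.

Step 16
Reactants: 28 C6 phosphonate ester boronate
Product: 30 butenolide diol: C7=C11 lactone with CH2OTBS on C11, free hydroxyls at C2 and C4, C8 tiglate, via butenolide phenylboronate 29 (not isolated)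
Conditions: LiCl, DBU, MeCN, 0 to 23 °C; then pinacol, THF/H2O, 23 °C
Reagents that add atoms: none
Why: Intramolecular Horner–Wadsworth–Emmons reaction under Masamune–Roush conditions closes the five-membered lactone on the C7 ketone; the mild base limits epimerisation at C8 and β-elimination of the silyloxy group. Transesterification with pinacol then releases the diol.

Step 17
Reactants: 30 butenolide diol
Product: 31 13-hydroxy butenolide triol (hydroxyls at C2, C4 and C13)
Conditions: HF·pyridine, pyridine/THF, 0 to 23 °C
Reagents that add atoms: none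
Why: Buffered fluoride desilylation of the primary allylic silyl ether; lactone and tiglate are stable.

Step 18
Reactants: 31 13-hydroxy butenolide triol
Product: 32 CNP0210373.1
Conditions: Ac2O, pyridine, CH2Cl2, 23 °C
Reagents that add atoms: acetic anhydride, CC(=O)OC(C)=O
Why: Acetylation esterifies the primary allylic and the secondary alcohol; the tertiary C4 alcohol does not react without stronger activation.

## Compound list

1 | tert-butyldimethyl(prop-2-yn-1-yloxy)silane | C#CCO[Si](C)(C)C(C)(C)C | starting material
2 | N-methoxy-N-methylacetamide | CC(=O)N(C)OC | starting material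
3 | lithium 3-[(tert-butyldimethylsilyl)oxy]prop-1-yn-1-ide | [Li+].[C-]#CCO[Si](C)(C)C(C)(C)C | intermediate
4 | 5-[(tert-butyldimethylsilyl)oxy]pent-3-yn-2-one | CC(=O)C#CCO[Si](C)(C)C(C)(C)C | intermediate
5 | benzyl 2-(diethoxyphosphoryl)acetate | CCOP(=O)(OCC)CC(=O)OCc1ccccc1 | starting material
6 | formaldehyde (as paraformaldehyde) | C=O | starting material
7 | benzyl 2-(diethoxyphosphoryl)-3-hydroxypropanoate (racemic) | CCOP(=O)(OCC)C(CO)C(=O)OCc1ccccc1 | intermediate
8 | benzyl 3-[(tert-butyldimethylsilyl)oxy]-2-(diethoxyphosphoryl)propanoate (racemic) | CCOP(=O)(OCC)C(CO[Si](C)(C)C(C)(C)C)C(=O)OCc1ccccc1 | intermediate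
9 | 3-[(tert-butyldimethylsilyl)oxy]-2-(diethoxyphosphoryl)propanoic acid (racemic) | CCOP(=O)(OCC)C(CO[Si](C)(C)C(C)(C)C)C(=O)O | intermediate
10 | 3-methylcyclopentane-1,2-dione | CC1CCC(=O)C1=O | starting material
11 | (2R,3R)-butane-2,3-diol | C[C@@H](O)[C@@H](C)O | starting material
12 | (2R,3R)-2,3,7-trimethyl-1,4-dioxaspiro[4.4]nonan-6-one (both C7 epimers) | CC1CCC2(O[C@H](C)[C@@H](C)O2)C1=O | intermediate
13 | potassium (2R,3R)-2,3,7-trimethyl-1,4-dioxaspiro[4.4]non-6-en-6-olate | CC1=C([O-])C2(O[C@H](C)[C@@H](C)O2)CC1.[K+] | intermediate
14 | tert-butyldimethyl{[(2R,3R)-2,3,7-trimethyl-1,4-dioxaspiro[4.4]non-6-en-6-yl]oxy}silane | CC1=C(O[Si](C)(C)C(C)(C)C)C2(O[C@H](C)[C@@H](C)O2)CC1 | intermediate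
15 | ring B/C cyclobutene (C1=C5; C1 CH2OTBS, C5 acetyl, β OTBS at C6, β methyl at C10, C7 (4R,5R)-dimethyldioxolane) | C1C[C@]2(C)C(CO[Si](C)(C)C(C)(C)C)=C(C(C)=O)[C@]2(O[Si](C)(C)C(C)(C)C)C13O[C@H](C)[C@@H](C)O3 | intermediate
16 | cis acetyl/silyloxymethyl cyclobutane (H1, H5 β; both carbon arms α, cis to ring C) | C1C[C@]2(C)[C@H](CO[Si](C)(C)C(C)(C)C)[C@H](C(C)=O)[C@]2(O[Si](C)(C)C(C)(C)C)C13O[C@H](C)[C@@H](C)O3 | intermediate
17 | trimethylsilyldiazomethane | C[Si](C)(C)C=[N+]=[N-] | starting material
18 | alkylidene carbene (16 with the acetyl oxygen replaced by the divalent carbon C3) | C1C[C@]2(C)[C@H](CO[Si](C)(C)C(C)(C)C)[C@H](C(C)=[C])[C@]2(O[Si](C)(C)C(C)(C)C)C13O[C@H](C)[C@@H](C)O3 | intermediate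
19 | tricyclic ring A cyclopentene (cis-syn-cis; C3=C4, exo OTBS at C2, β OTBS at C6, C7 dioxolane) | C1C[C@]2(C)[C@@H]3[C@@H](O[Si](C)(C)C(C)(C)C)C=C(C)[C@@H]3[C@]2(O[Si](C)(C)C(C)(C)C)C14O[C@H](C)[C@@H](C)O4 | intermediate
20 | C4 carbinol (exo OH and endo methyl at C4; C7 dioxolane) | C1C[C@]2(C)[C@@H]3[C@@H](O[Si](C)(C)C(C)(C)C)C[C@@](C)(O)[C@@H]3[C@]2(O[Si](C)(C)C(C)(C)C)C14O[C@H](C)[C@@H](C)O4 | intermediate
21 | C7 ketone | C1C[C@]2(C)[C@@H]3[C@@H](O[Si](C)(C)C(C)(C)C)C[C@@](C)(O)[C@@H]3[C@]2(O[Si](C)(C)C(C)(C)C)C1=O | intermediate
22 | dipotassium C7,C8-enolate C4-alkoxide of 21 | [K+].[K+].[O-]C1=CC[C@]2(C)[C@@H]3[C@@H](O[Si](C)(C)C(C)(C)C)C[C@@](C)([O-])[C@@H]3[C@]12O[Si](C)(C)C(C)(C)C | intermediate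
23 | C8 alcohol (exo OH at C8) | O[C@H]1C[C@]2(C)[C@@H]3[C@@H](O[Si](C)(C)C(C)(C)C)C[C@@](C)(O)[C@@H]3[C@]2(O[Si](C)(C)C(C)(C)C)C1=O | intermediate
24 | (E)-2-methylbut-2-enoyl chloride (tigloyl chloride) | C/C=C(\C)C(Cl)=O | starting material
25 | C8 tiglate | C/C=C(\C)C(=O)O[C@H]1C[C@]2(C)[C@@H]3[C@@H](O[Si](C)(C)C(C)(C)C)C[C@@](C)(O)[C@@H]3[C@]2(O[Si](C)(C)C(C)(C)C)C1=O | intermediate
26 | triol (C2, C4, C6 hydroxyls; C7 ketone; C8 tiglate) | C/C=C(\C)C(=O)O[C@H]1C[C@]2(C)[C@@H]3[C@@H](O)C[C@@](C)(O)[C@@H]3[C@]2(O)C1=O | intermediate
27 | C2,C4-O-phenylboronate of 26 | C/C=C(\C)C(=O)O[C@H]1C[C@]2(C)[C@@H]3[C@@H](OB5c4ccccc4)C[C@@](C)(O5)[C@@H]3[C@]2(O)C1=O | intermediate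
28 | C6 phosphonate ester of 27 | C/C=C(\C)C(=O)O[C@H]1C[C@]2(C)[C@@H]3[C@@H](OB5c4ccccc4)C[C@@](C)(O5)[C@@H]3[C@]2(OC(=O)C(CO[Si](C)(C)C(C)(C)C)P(=O)(OCC)OCC)C1=O | intermediate
29 | butenolide phenylboronate | C/C=C(\C)C(=O)O[C@H]1C[C@]2(C)[C@@H]3[C@@H](OB5c4ccccc4)C[C@@](C)(O5)[C@@H]3[C@@]23OC(=O)C(CO[Si](C)(C)C(C)(C)C)=C13 | intermediate
30 | butenolide diol with C13 OTBS | C/C=C(\C)C(=O)O[C@H]1C[C@]2(C)[C@@H]3[C@@H](O)C[C@@](C)(O)[C@@H]3[C@@]23OC(=O)C(CO[Si](C)(C)C(C)(C)C)=C13 | intermediate
31 | 13-hydroxy butenolide triol | C/C=C(\C)C(=O)O[C@H]1C[C@]2(C)[C@@H]3[C@@H](O)C[C@@](C)(O)[C@@H]3[C@@]23OC(=O)C(CO)=C13 | intermediate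
32 | CNP0210373.1 | C/C=C(\C)C(=O)O[C@H]1C[C@]2(C)[C@@H]3[C@@H](OC(C)=O)C[C@@](C)(O)[C@@H]3[C@@]23OC(=O)C(COC(C)=O)=C13 | target

## Step count and weakest steps

Total: 18 steps. Longest linear sequence: 14 steps (steps 5 to 18, from 10). Ynone 4 takes one step and acid 9 three.

**Step 9 (key step).** The carbene may fail to reach the C2–H bond: closure builds the strained syn cup, so decay by 1,2-shift or intermolecular reaction can compete, and the basic reagent may enolise and epimerise C5 before it adds. Fallback by ring-closing metathesis, from 16 back to 19: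
- methylenation of the ketone with methylenetriphenylphosphorane gives the isopropenyl compound F1;
- Bu4NF at 0 °C removes only the primary silyl ether to give alcohol F2;
- Dess–Martin oxidation gives aldehyde F3;
- vinylmagnesium bromide gives allylic alcohol F4, the exo-hydroxy epimer being separated;
- TBSOTf/2,6-lutidine gives diene F5;
- second-generation Grubbs catalyst closes the C3=C4 bond to give 19.

**Step 7.** The silyl triflimide generated from Tf2NH may ionise the ketal beside the enol ether (siloxyallyl cation pathways), or silyl transfer may outrun closure at the hindered C6 and stop at the open Michael adduct; separation of the ketal diastereomers may also be poor. Fallback, from 10 back to 15, carrying C7 through the cycloaddition as a silyl-protected carbinol: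
- TBSCl/imidazole on 10 gives the silyloxy enone F6;
- NaBH4/CeCl3·7H2O gives allylic alcohol F7;
- Et3SiCl/imidazole gives bis-silyl ether F8;
- the same cycloaddition with 4 gives cyclobutene F9 (racemic, either C7 epimer);
- PPTS/MeOH removes the triethylsilyl group to give alcohol F10;
- Dess–Martin oxidation gives ketone F11;
- acid-catalysed ketalisation with 11 (the conjugated acetyl group is the slower carbonyl) and separation of diastereomers gives 15.

**Step 8.** Hydrogen may add to the α face, or C5 may epimerise through the enol on the catalyst; either outcome loses the cis, α arrangement of the two arms. Fallback by hydroxyl-directed homogeneous hydrogenation, from 15 back to 16: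
- HF·pyridine removes both silyl groups to give diol F12;
- [Ir(cod)(PCy3)(py)]PF6/H2 in CH2Cl2 delivers hydrogen syn to the β hydroxyl at C6 to give F13;
- immediate TBSOTf/2,6-lutidine at −78 °C, before the β-hydroxy ketone can cleave, gives 16.

**Step 15.** Acylation of the hindered tertiary α-ketol hydroxyl by the α-branched acid may be slow, and long exposure to base risks α-ketol ring expansion of the cyclobutanol. Fallback, from 26 (through boronate 27 as in the route) to 31:
- Meldrum's acid in toluene at 90 °C acylates the C6 hydroxyl through a ketene to give malonic half-ester F14;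
- piperidinium acetate closes the lactone by Knoevenagel condensation to give carboxy-butenolide F15;
- BH3·SMe2 reduces the acid selectively to give hydroxymethyl butenolide boronate F16;
- pinacol releases 31.

**Step 16.** The phosphonate anion may lose silanolate by β-elimination before it cyclises, and C8 may epimerise through the dienolate of the product. Fallback, from 26 (through 27) to 31:
- bromo(diethoxyphosphoryl)acetic acid with DCC gives bromophosphonate ester F17;
- LiCl/DBU gives bromobutenolide boronate F18;
- pinacol gives bromobutenolide diol F19;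
- Stille coupling with (tributylstannyl)methanol and Pd(PPh3)4 in dioxane at 90 °C gives 31.

## Further compounds

F1 | step 9 | isopropenyl compound (16 with C=CH2 in place of C=O) | C1C[C@]2(C)[C@H](CO[Si](C)(C)C(C)(C)C)[C@H](C(C)=C)[C@]2(O[Si](C)(C)C(C)(C)C)C13O[C@H](C)[C@@H](C)O3
F2 | step 9 | primary alcohol | C1C[C@]2(C)[C@H](CO)[C@H](C(C)=C)[C@]2(O[Si](C)(C)C(C)(C)C)C13O[C@H](C)[C@@H](C)O3
F3 | step 9 | aldehyde | C1C[C@]2(C)[C@H](C=O)[C@H](C(C)=C)[C@]2(O[Si](C)(C)C(C)(C)C)C13O[C@H](C)[C@@H](C)O3
F4 | step 9 | allylic alcohol | C1C[C@]2(C)[C@H]([C@@H](O)C=C)[C@H](C(C)=C)[C@]2(O[Si](C)(C)C(C)(C)C)C13O[C@H](C)[C@@H](C)O3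
F5 | step 9 | silylated diene | C1C[C@]2(C)[C@H]([C@@H](O[Si](C)(C)C(C)(C)C)C=C)[C@H](C(C)=C)[C@]2(O[Si](C)(C)C(C)(C)C)C13O[C@H](C)[C@@H](C)O3
F6 | step 7 | 2-[(tert-butyldimethylsilyl)oxy]-3-methylcyclopent-2-en-1-one | CC1=C(O[Si](C)(C)C(C)(C)C)C(=O)CC1
F7 | step 7 | 2-[(tert-butyldimethylsilyl)oxy]-3-methylcyclopent-2-en-1-ol (racemic) | CC1=C(O[Si](C)(C)C(C)(C)C)C(O)CC1
F8 | step 7 | 1-[(tert-butyldimethylsilyl)oxy]-2-methyl-5-[(triethylsilyl)oxy]cyclopentene (racemic) | CC1=C(O[Si](C)(C)C(C)(C)C)C(O[Si](CC)(CC)CC)CC1
F9 | step 7 | cyclobutene with C7 triethylsilyloxy group (racemic, drawn as the enantiomer leading to 15) | C1C[C@]2(C)C(CO[Si](C)(C)C(C)(C)C)=C(C(C)=O)[C@]2(O[Si](C)(C)C(C)(C)C)C1O[Si](CC)(CC)CC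
F10 | step 7 | cyclobutene C7 alcohol (racemic) | C1C[C@]2(C)C(CO[Si](C)(C)C(C)(C)C)=C(C(C)=O)[C@]2(O[Si](C)(C)C(C)(C)C)C1O
F11 | step 7 | cyclobutene C7 ketone (racemic) | C1C[C@]2(C)C(CO[Si](C)(C)C(C)(C)C)=C(C(C)=O)[C@]2(O[Si](C)(C)C(C)(C)C)C1=O
F12 | step 8 | cyclobutene diol (free hydroxyls at C2 and C6) | C1C[C@]2(C)C(CO)=C(C(C)=O)[C@]2(O)C13O[C@H](C)[C@@H](C)O3
F13 | step 8 | saturated diol (H1, H5 β) | C1C[C@]2(C)[C@H](CO)[C@H](C(C)=O)[C@]2(O)C13O[C@H](C)[C@@H](C)O3
F14 | step 15 | C6 malonic half-ester boronate | C/C=C(\C)C(=O)O[C@H]1C[C@]2(C)[C@@H]3[C@@H](OB5c4ccccc4)C[C@@](C)(O5)[C@@H]3[C@]2(OC(=O)CC(=O)O)C1=O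
F15 | step 15 | carboxy-butenolide boronate | C/C=C(\C)C(=O)O[C@H]1C[C@]2(C)[C@@H]3[C@@H](OB5c4ccccc4)C[C@@](C)(O5)[C@@H]3[C@@]23OC(=O)C(C(=O)O)=C13
F16 | step 15 | hydroxymethyl butenolide boronate | C/C=C(\C)C(=O)O[C@H]1C[C@]2(C)[C@@H]3[C@@H](OB5c4ccccc4)C[C@@](C)(O5)[C@@H]3[C@@]23OC(=O)C(CO)=C13
F17 | step 16 | C6 bromophosphonate ester boronate | C/C=C(\C)C(=O)O[C@H]1C[C@]2(C)[C@@H]3[C@@H](OB5c4ccccc4)C[C@@](C)(O5)[C@@H]3[C@]2(OC(=O)C(Br)P(=O)(OCC)OCC)C1=O
F18 | step 16 | bromobutenolide boronate | C/C=C(\C)C(=O)O[C@H]1C[C@]2(C)[C@@H]3[C@@H](OB5c4ccccc4)C[C@@](C)(O5)[C@@H]3[C@@]23OC(=O)C(Br)=C13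
F19 | step 16 | bromobutenolide diol | C/C=C(\C)C(=O)O[C@H]1C[C@]2(C)[C@@H]3[C@@H](O)C[C@@](C)(O)[C@@H]3[C@@]23OC(=O)C(Br)=C13
A1 | alternative 1 | ten-membered triene lactone (both ring olefins ring-cis) | O[C@H]1C/C(C)=C\[C@@H](OC(C)=O)C[C@@](C)(O)/C=C2/OC(=O)C(COC(C)=O)=C12
A2 | alternative 1 | 8-hydroxy 5-4-5 tetracycle (32 lacking the tiglate) | O[C@H]1C[C@]2(C)[C@@H]3[C@@H](OC(C)=O)C[C@@](C)(O)[C@@H]3[C@@]23OC(=O)C(COC(C)=O)=C13
A3 | alternative 2 | ring A/B α-methylene cyclobutanone | C=C1[C@@H]2[C@@H](O[Si](C)(C)C(C)(C)C)C[C@@](C)(O[Si](CC)(CC)CC)[C@@H]2C1=O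
A4 | alternative 2 | C10-quaternary cyclobutanone with dithiane chain | CC1(SCCCS1)C[C@]2(C)[C@@H]3[C@@H](O[Si](C)(C)C(C)(C)C)C[C@@](C)(O[Si](CC)(CC)CC)[C@@H]3C2=O
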